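(The readings were generated by integration with made-up constants.)

A small charge of single-handed free catalyst, 50 mM, works on a racemate, and the question is how pure the right-handed substrate left behind becomes in the flask.

| flask | left-handed substrate | right-handed substrate | solid reagent | free catalyst | added ligand | remark | time |
|---|---|---|---|---|---|---|---|
| blue | 0.50 M | 0.50 M | 0.75 M | 50 mM | 38 mM | run made earlier |  |
| violet | 0.50 M | 0.50 M | 0.75 M | 50 mM | 150 mM | run made earlier |  |
| flask | 0.50 M | 0.50 M | 0.750 M | 50 mM | 76 mM |  | 20 h |

- blue (time / h: right-handed substrate / %, left-handed substrate / %): 1.50: 48, 37; 3.00: 46, 28; 5.00: 47, 12; 6.00: 45, 7; 8.00: 43, 4; 10.0: 39, 2; 12.0: 40, 2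
- violet (time / h: right-handed substrate / %, left-handed substrate / %): 0.667: 50, 45; 2.00: 48, 36; 3.00: 49, 29; 5.00: 49, 21; 8.00: 46, 5; 10.0: 45, 5; 12.0: 44, 3

(standard deviation of a reading: 1.5 percentage points)

- whether the excess of right-handed substrate over left-handed substrate among what is left of the two reaches 80 % by 20 h (yes / no)
- the highest excess of right-handed substrate over left-handed substrate among what is left of the two up to 20 h

- free catalyst is single-handed; left-handed substrate and right-handed substrate are mirror images of each other, charged as a racemate, each of them at the stated concentration
- solid reagent is a solid; its amount is given per volume of the solution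
- at the start none of the solid reagent is in solution

The last blue reading gives 14.4 for the number I carry, the selectivity factor s: the logarithm of the fraction of its own charge left of the left-handed substrate, over the same logarithm for the right-handed substrate. On this scale 1 is the symmetric zero, where both fall alike and no excess appears. The last violet reading gives 22.0, but the left-handed readings behind these values, 2 % in blue and 3 % in violet, each carry a scatter of 1.5 percentage points, so I keep the lower value.

An excess of 80 % means left-handed over right-handed substrate stands at 0.111. So, with s held constant along the run, the right-handed substrate need fall to 84.9 % of its own charge by s, or 90.1 % by the violet value. I take one number as enough for the yes, since the flask's ligand, 76 mM, lies between the two runs' charges, and the readings of both runs pass that level. Taking one solid reagent per substrate reacted, reaching that point in the flask needs 0.528 M, less than the 0.750 M charged. I say yes, and I expect a top above the 87.2 % of the last violet reading, which is lower than the 90.5 % of the last blue reading.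

The forecast says yes and gives a top of 98 %, a value where mine is only an expected floor: “Both runs show the left-handed substrate being consumed much faster than the right-handed one”.

The flask answers yes, with a top of 99.6 %, and runs by this scheme:

    free catalyst + left-handed substrate ⇌ catalyst intermediate A (K = 48.0 M⁻¹, k = 45.0 M⁻¹ h⁻¹)
    free catalyst + right-handed substrate ⇌ catalyst intermediate B (K = 1.30 M⁻¹, k = 180 M⁻¹ h⁻¹)
    partner + catalyst intermediate A → free catalyst + left-handed product (k = 22.0 M⁻¹ h⁻¹)
    partner + catalyst intermediate B → free catalyst + right-handed product (k = 10.0 M⁻¹ h⁻¹)
    free catalyst + added ligand ⇌ idle complex, settled at all times (K = 18.0 M⁻¹)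
    partner ⇌ dormant form (K = 2.50, k = 0.220 h⁻¹)
    solid reagent ⇌ partner, rate k7*(cs7 - [partner]) while solid is left; crystals form when [partner] > cs7 (solubility = 0.240 M, k = 0.810 h⁻¹)

The flask's excess passes 80 % at 7.69 h, with 51.0 % of the two charged reacted, where s asked for 52.8 %. At that moment 44.1 % of the two charged is still right-handed substrate, which is 88.2 % of its own charge against the 84.9 % reckoned from s.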